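**Retrosynthetic overview**

1. The phenol O–H is freed last from a methyl ether. The diaryl ether bond from O2 to ring B is cut to a ring A phenol and a (2,4-dibromophenyl)iodonium salt, so ring B is bought ready-made.
2. The two oxygens of ring A are told apart at 3,4,5-tribromocatechol: its dianion is methylated at O1 (next to C6–H), leaving the bromine-flanked O2 for arylation.
3. The strategy rests on this feature of ring A: bromine on three neighbouring carbons C3, C4, C5, then C6–H, and oxygen on the vicinal pair C1, C2. This is a 1,2,3-tribromobutadiene unit (C3–C6) joined to a cis-enediol unit (C1–C2).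
4. Ring A is therefore cut at C1–C6 and C2–C3 into 2,3,4-tribromothiophene 1,1-dioxide and vinylene carbonate: (4+2) cycloaddition, loss of SO2, then DDQ aromatisation and carbonate hydrolysis.
5. Ring order: ring A is the only ring made (step 3); ring B comes from 2,4-dibromo-1-iodobenzene.

Key step: step 3

Remark: the target is achiral. Compounds 6 and 7 are racemic (one enantiomer drawn) and their two stereocentres are erased in step 4.

**Route**

Step 1
Reactants: 1 tetrabromothiophene
Product: 3 2,3,4-tribromothiophene, via 3,4,5-tribromo-2-thienyllithium 2 (not isolated)
Conditions: n-BuLi (1.0 equiv), Et2O, −78 °C; then H2O, −78 °C → rt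
Reagents that add atoms: none
Why: Bromine–lithium exchange on a perbrominated thiophene takes place at an alpha carbon, where the carbanion is best stabilised, and at −78 °C with one equivalent of n-BuLi the monolithio compound 2 should be stable to halogen scrambling, so that protonation leaves the single C–H at C5.

Step 2
Reactants: 3 2,3,4-tribromothiophene
Product: 4 2,3,4-tribromothiophene 1,1-dioxide
Conditions: H2O2 (50% aq.), (CF3CO)2O, CH2Cl2, 0 °C → rt
Reagents that add atoms: hydrogen peroxide, OO, delivered as trifluoroperacetic acid, OOC(=O)C(F)(F)F, made in the flask with trifluoroacetic anhydride, O=C(OC(=O)C(F)(F)F)C(F)(F)F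
Why: Oxidation at sulfur (thiophene to thiophene S,S-dioxide) by the strongly electrophilic trifluoroperacetic acid, the usual reagent for electron-poor halothiophenes, should give the dioxide without attack on the brominated ring carbons, and the three bromines should make the dioxide isolable.

Step 3
Reactants: 4 2,3,4-tribromothiophene 1,1-dioxide; 5 vinylene carbonate
Product: 7 cis-4,5,6-tribromo-3a,7a-dihydro-1,3-benzodioxol-2-one (racemic), via bicyclic sulfone adduct 6 (not isolated)
Conditions: 5 (8 equiv), BHT (cat.), PhCl, 120 °C, slow addition of 4, argon purge
Reagents that add atoms: none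
Why: The non-aromatic, electron-poor diene of 4 should add across the C=C of 5 in a concerted Diels–Alder reaction of inverse electron demand, forming C1–C6 and C2–C3 of ring A in one event, and the 7-thiabicyclo[2.2.1]heptene 7,7-dioxide 6 should then lose SO2 by cheletropic extrusion at the same temperature. The closest known reaction type is the cycloaddition of tetrachloro- and other halogenated thiophene 1,1-dioxides to alkenes, which gives halogenated cyclohexa-1,3-dienes with spontaneous loss of SO2, and vinylene carbonate is known to add to perhalogenated dienes on heating. Ring A is closed as a six-membered carbocycle by this intermolecular (4+2) cycloaddition, the SO2 bridge being only a transient one-atom link. The two new stereocentres (C3a and C7a, the later C2 and C1 of ring A) are set cis by suprafacial addition to the ring-locked Z alkene of 5; 7 is racemic, and the endo or exo sense of 6 is of no consequence once the bridge is gone. No regiochemistry has to be controlled, since the dienophile is symmetric and both of its carbons carry oxygen; what the step needs is cross-addition ahead of self-dimerisation of 4, which the three bromines on the diene, the excess of 5 and the slow addition of 4 should secure. The product diene is too electron-poor and hindered to add a second dienophile, and the neutral medium leaves the carbonate in place, so that no elimination to a monophenol is to be expected.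

Step 4
Reactants: 7 cis-4,5,6-tribromo-3a,7a-dihydro-1,3-benzodioxol-2-one
Product: 8 4,5,6-tribromo-1,3-benzodioxol-2-one
Conditions: DDQ (1.5 equiv), PhCl, 120 °C
Reagents that add atoms: none
Why: DDQ dehydrogenation of a cyclohexa-1,3-diene: hydride abstraction from an allylic, oxygen-bearing ring-fusion C–H gives an arenium ion that loses the neighbouring cis proton, the gain of aromaticity drives it, and the carbonate keeps both oxygens acylated so that neither elimination to a monophenol nor oxidation on to an o-quinone should set in; both stereocentres are erased here.

Step 5
Reactants: 8 4,5,6-tribromo-1,3-benzodioxol-2-one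
Product: 9 3,4,5-tribromobenzene-1,2-diol
Conditions: NaOH (aq., 4 equiv), THF, 0 °C → rt, argon; then 1 M HCl
Reagents that add atoms: none
Why: Saponification of an aryl carbonate, fast because each phenoxide is a good leaving group and the half-carbonate decarboxylates, should free both hydroxyls, while cold hydroxide leaves the aryl bromides alone and exclusion of air protects the catecholate.

Step 6
Reactants: 9 3,4,5-tribromobenzene-1,2-diol
Product: 11 2,3,4-tribromo-6-methoxyphenol, via disodium 3,4,5-tribromocatecholate 10 (not isolated)
Conditions: NaH (2.2 equiv), DMF, 0 °C; then MeI (1.0 equiv), 0 °C → rt; aq. HCl work-up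
Reagents that add atoms: iodomethane, CI
Why: Williamson etherification of a catechol dianion with one equivalent of electrophile, which is known to fall on the more basic oxygen: O1 (next to C6–H) has no ortho bromine and is the less hindered, so it should be methylated, and the remaining bromine-flanked O2 monoanion is much less nucleophilic than the dianion, which should hold the reaction at the mono-ether.

Step 7
Reactants: 12 2,4-dibromo-1-iodobenzene; 13 1,3,5-trimethoxybenzene
Product: 15 (2,4-dibromophenyl)(2,4,6-trimethoxyphenyl)iodonium tosylate, via Koser-type hydroxy(tosyloxy)iodoarene 14 (not isolated)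
Conditions: mCPBA (1.1 equiv), TsOH·H2O (1.0 equiv), MeCN, 77 °C; then 13, 77 °C → rt
Reagents that add atoms: p-toluenesulfonic acid monohydrate, Cc1ccc(cc1)S(=O)(=O)O.O
Why: One-pot synthesis of an aryl(trimethoxyphenyl)iodonium tosylate: mCPBA and TsOH oxidise the aryl iodide to the Koser-type trivalent iodine species 14, which then substitutes the very electron-rich arene 13 at a ring C–H, and the aryl bromides take no part.

Step 8
Reactants: 11 2,3,4-tribromo-6-methoxyphenol; 15 (2,4-dibromophenyl)(2,4,6-trimethoxyphenyl)iodonium tosylate
Product: 16 1,2,3-tribromo-4-(2,4-dibromophenoxy)-5-methoxybenzene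
Conditions: K2CO3 (1.5 equiv), MeCN, 60 °C
Reagents that add atoms: none
Why: Metal-free O-arylation of a phenoxide with a diaryliodonium salt by ligand exchange at trivalent iodine and ligand coupling, in which the electron-poor, ortho-substituted 2,4-dibromophenyl group is the one transferred and the trimethoxyphenyl group leaves as its iodide; O1 is capped, so only the bromine-flanked O2 can react, and without a transition metal no C–Br bond should be touched.

Step 9
Reactants: 16 1,2,3-tribromo-4-(2,4-dibromophenoxy)-5-methoxybenzene
Product: 18 3,4,5-tribromo-2-(2,4-dibromophenoxy)phenol (target), via aryloxydibromoborane 17 (not isolated)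
Conditions: BBr3 (2 equiv), CH2Cl2, −78 °C → rt; then H2O
Reagents that add atoms: none
Why: BBr3 demethylation of an aryl methyl ether: the Lewis acid binds the methoxy oxygen and bromide attacks the methyl carbon in an SN2 step to give 17, which water hydrolyses, while the diaryl ether offers no sp3 carbon and the aryl bromides are inert, as in the usual conversion of methoxylated polybrominated diphenyl ethers into the phenols.

**Compound list**

1 | tetrabromothiophene | Brc1sc(Br)c(Br)c1Br | starting material
2 | 3,4,5-tribromo-2-thienyllithium | [Li]c1sc(Br)c(Br)c1Br | intermediate (not isolated)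
3 | 2,3,4-tribromothiophene | Brc1csc(Br)c1Br | intermediate
4 | 2,3,4-tribromothiophene 1,1-dioxide | O=S1(=O)C=C(Br)C(Br)=C1Br | intermediate
5 | vinylene carbonate (1,3-dioxol-2-one) | O=C1OC=CO1 | starting material
6 | bicyclic sulfone adduct: 1,2,3-tribromo-7-thiabicyclo[2.2.1]hept-2-ene 7,7-dioxide with the cyclic carbonate cis-fused at C5 and C6 (endo isomer drawn, racemic) | O=S1(=O)[C@]2(Br)C(Br)=C(Br)[C@H]1[C@H]1OC(=O)O[C@H]12 | intermediate (not isolated)
7 | cis-4,5,6-tribromo-3a,7a-dihydro-1,3-benzodioxol-2-one (racemic, one enantiomer drawn) | O=C1O[C@@H]2C=C(Br)C(Br)=C(Br)[C@@H]2O1 | intermediate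
8 | 4,5,6-tribromo-1,3-benzodioxol-2-one | O=C1Oc2cc(Br)c(Br)c(Br)c2O1 | intermediate
9 | 3,4,5-tribromobenzene-1,2-diol (3,4,5-tribromocatechol) | Oc1cc(Br)c(Br)c(Br)c1O | intermediate
10 | disodium 3,4,5-tribromobenzene-1,2-diolate | [Na+].[Na+].[O-]c1cc(Br)c(Br)c(Br)c1[O-] | intermediate (not isolated)
11 | 2,3,4-tribromo-6-methoxyphenol | COc1cc(Br)c(Br)c(Br)c1O | intermediate
12 | 2,4-dibromo-1-iodobenzene | Brc1ccc(I)c(Br)c1 | starting material
13 | 1,3,5-trimethoxybenzene | COc1cc(OC)cc(OC)c1 | starting material
14 | 2,4-dibromo-1-[hydroxy(tosyloxy)-λ3-iodanyl]benzene | Cc1ccc(cc1)S(=O)(=O)OI(O)c1ccc(Br)cc1Br | intermediate (not isolated)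
15 | (2,4-dibromophenyl)(2,4,6-trimethoxyphenyl)iodonium tosylate | COc1cc(OC)c([I+]c2ccc(Br)cc2Br)c(OC)c1.Cc1ccc(cc1)S(=O)(=O)[O-] | intermediate
16 | 1,2,3-tribromo-4-(2,4-dibromophenoxy)-5-methoxybenzene | COc1cc(Br)c(Br)c(Br)c1Oc1ccc(Br)cc1Br | intermediate
17 | dibromo[3,4,5-tribromo-2-(2,4-dibromophenoxy)phenoxy]borane | BrB(Br)Oc1cc(Br)c(Br)c(Br)c1Oc1ccc(Br)cc1Br | intermediate (not isolated)
18 | 3,4,5-tribromo-2-(2,4-dibromophenoxy)phenol | Oc1cc(Br)c(Br)c(Br)c1Oc1ccc(Br)cc1Br | target

**Step count**

Total: 9 steps. Longest linear sequence: 8 steps (steps 1–6, 8, 9); step 7 is a one-step side branch.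

**Steps most likely to fail**

Step 3. The dienophile may react too slowly, so that 4 is used up by self-cycloaddition (one molecule as diene, the C4=C5 bond of a second as dienophile, then loss of SO2). At the temperature needed, the adduct may also lose CO2 and go on to a monophenol. The fallback gives up the cycloaddition. It does not set out from a numbered compound of the route but from commercial guaiacol F1, and it comes back to the route at compound 11. Guaiacol F1 with Br2 (3.1 equiv) in AcOH at rt should be brominated para and ortho to the free hydroxyl and then para to the methoxy group. This is the classical tribromination pattern and gives 2,3,4-tribromo-6-methoxyphenol, which is compound 11. Steps 7, 8 and 9 then follow unchanged.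

Step 4. Hydride abstraction from the electron-poor, tribrominated diene may be slow. Forcing conditions may then lead to loss of the carbonate by elimination to a monophenol, or to addition of DDQ across the diene. The fallback sets out from compound 7 and comes back at compound 9. It replaces C–H dehydrogenation by alcohol oxidation. Methanolysis of the carbonate (K2CO3 cat., MeOH, 0 °C) should give cis-3,4,5-tribromocyclohexa-3,5-diene-1,2-diol F2. Activated MnO2 in CH2Cl2 at rt should oxidise either allylic hydroxyl to an α-hydroxy dienone, which is the keto tautomer of 9 and should enolise at once. A wash with aqueous Na2S2O4 returns any o-quinone formed by overoxidation to the catechol 9.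

Step 6. The two phenoxides of the dianion may be discriminated poorly, giving the regioisomeric mono-ether, and alkylation may run on to the dimethyl ether. The fallback sets out from compound 9 and comes back at compound 11. Exhaustive methylation (MeI excess, K2CO3, acetone, reflux) should give 1,2,3-tribromo-4,5-dimethoxybenzene F3. BCl3 (1.1 equiv, CH2Cl2, −78 → 0 °C) should then cleave one methyl ether selectively. The methoxy group on O2 is flanked by bromine and by the other methoxy group, is twisted out of the ring plane and is the more basic, so it should bind the Lewis acid and be cleaved, as is known for methoxy groups with two ortho neighbours. This leaves the O1 methyl ether, that is compound 11.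

**Further compounds**

F1 | step 3 | guaiacol (2-methoxyphenol) | COc1ccccc1O
F2 | step 4 | cis-3,4,5-tribromocyclohexa-3,5-diene-1,2-diol (racemic, one enantiomer drawn) | O[C@@H]1C=C(Br)C(Br)=C(Br)[C@@H]1O
F3 | step 6 | 1,2,3-tribromo-4,5-dimethoxybenzene | COc1cc(Br)c(Br)c(Br)c1OC
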